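**Assumption:** the SMILES carries no stereodescriptor (no stereocentre; the dienone ring is symmetric, so the exocyclic C=C has no E/Z isomers). The target is therefore made as drawn, with no control of the hindered aryl–C(methylidene) axis.

## Retrosynthetic overview

1. 11 ⇒ Sonogashira coupling at the di-ortho C–Br of bromo quinone methide 9 with 4-ethynylphenol 10 (alkyne last, amine base only).
2. 9 ⇒ sterically controlled mono-Suzuki coupling of dibromo quinone methide 7 with 4-hydroxyphenylboronic acid 8.
3. 7 ⇒ loss of water from 4-hydroxyphenyl triaryl carbinol 6 (hydroxytrityl cation → cyclohexadienone), the ring event presumed for selaginellins in the plant; 6 ⇒ aryllithium 3 (LDA on 2,4-dibromotoluene 1) + transiently silylated 4-hydroxybenzophenone 2.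
4. Ring order: the three benzene rings are bought intact. The only ring generated is the quinone-methide ring, made first (step 1) and carried unprotected through both couplings.

## Route

**Step 1**
Reactants: 1 2,4-dibromotoluene; 2 4-hydroxybenzophenone
Product: 7 4-[(2,6-dibromo-3-methylphenyl)(phenyl)methylidene]cyclohexa-2,5-dien-1-one, via aryllithium 3 (not isolated), via silyl ether 4 (not isolated), via lithium alkoxide 5 (not isolated), via triaryl carbinol 6 (not isolated)
Conditions: 1 (1.3 eq), LDA (commercial, 1.2 eq), THF, −78 °C, 1 h; 2, HMDS (0.6 eq), TMSCl (1 mol %), PhMe, 80 °C, evaporated, added in THF at −78 °C, 2 h; 2 M HCl, −78 °C → rt; TsOH (cat.), PhMe, 60 °C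
Reagents that add atoms: none
Why: Directed ortho-lithiation removes the proton flanked by both bromines (the 2,6-dihaloaryllithium is stable at −78 °C), the aryllithium adds 1,2 to the non-enolisable diaryl ketone as other 2,6-dihalo- and perhaloaryllithiums do with benzophenones, and acid then removes the silyl group and ionises the carbinol to a 4-hydroxytrityl cation that loses its phenolic proton (dehydrative dearomatisation, the classical fuchsone formation); the carbinol stereocentre of 5 and 6 is racemic and is erased when the C=C forms.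

**Step 2**
Reactants: 7 4-[(2,6-dibromo-3-methylphenyl)(phenyl)methylidene]cyclohexa-2,5-dien-1-one; 8 4-hydroxyphenylboronic acid
Product: 9 4-[(3-bromo-4'-hydroxy-4-methyl-[1,1'-biphenyl]-2-yl)(phenyl)methylidene]cyclohexa-2,5-dien-1-one
Conditions: 8 (1.3 eq), Pd(PPh3)4 (5 mol %), 2 M aq Na2CO3, DME, 75 °C; dilute AcOH work-up
Reagents that add atoms: none
Why: Suzuki–Miyaura coupling under steric control: the PPh3-ligated catalyst should insert only into the C–Br with a single ortho neighbour, the C–Br wedged between CH3 and the diarylmethylidene group stays inert (so no double coupling), the free phenols are tolerated, and the fully substituted, shielded methide carbon resists 1,6-addition while the acidic work-up guarantees the quinone-methide form; no stereocentre is formed.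

**Step 3**
Reactants: 9 4-[(3-bromo-4'-hydroxy-4-methyl-[1,1'-biphenyl]-2-yl)(phenyl)methylidene]cyclohexa-2,5-dien-1-one; 10 4-ethynylphenol
Product: 11 selaginellin A, 4-[{4'-hydroxy-3-[(4-hydroxyphenyl)ethynyl]-4-methyl-[1,1'-biphenyl]-2-yl}(phenyl)methylidene]cyclohexa-2,5-dien-1-one
Conditions: 10 (1.5 eq, slow addition), Pd(PhCN)2Cl2 (5 mol %), [HP(t-Bu)3]BF4 (10 mol %), CuI (5 mol %), i-Pr2NH (3 eq), dioxane, 55 °C, degassed
Reagents that add atoms: none
Why: Sonogashira coupling with the P(t-Bu)3–Pd/CuI system, which inserts into di-ortho-substituted aryl bromides under mild conditions; the planar methide carbon is less bulky than a trityl carbinol would be, the amine base tolerates both free phenols, and no hydroxide or alkoxide is present that could attack the new alkyne or the quinone methide; no stereocentre is formed.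

## Compound list

1 | 2,4-dibromotoluene | Cc1ccc(Br)cc1Br | starting material
2 | 4-hydroxybenzophenone | O=C(c1ccccc1)c1ccc(O)cc1 | starting material
3 | 2,6-dibromo-3-methylphenyllithium | [Li]c1c(Br)ccc(C)c1Br | intermediate
4 | 4-(trimethylsilyloxy)benzophenone | C[Si](C)(C)Oc1ccc(cc1)C(=O)c1ccccc1 | intermediate
5 | lithium (2,6-dibromo-3-methylphenyl)(phenyl)[4-(trimethylsilyloxy)phenyl]methoxide (racemic) | [Li]OC(c1ccccc1)(c1ccc(O[Si](C)(C)C)cc1)c1c(Br)ccc(C)c1Br | intermediate
6 | 4-[(2,6-dibromo-3-methylphenyl)(hydroxy)(phenyl)methyl]phenol (racemic) | OC(c1ccccc1)(c1ccc(O)cc1)c1c(Br)ccc(C)c1Br | intermediate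
7 | 4-[(2,6-dibromo-3-methylphenyl)(phenyl)methylidene]cyclohexa-2,5-dien-1-one | Cc1ccc(Br)c(C(=C2C=CC(=O)C=C2)c2ccccc2)c1Br | intermediate
8 | 4-hydroxyphenylboronic acid | OB(O)c1ccc(O)cc1 | starting material
9 | 4-[(3-bromo-4'-hydroxy-4-methyl-[1,1'-biphenyl]-2-yl)(phenyl)methylidene]cyclohexa-2,5-dien-1-one | Cc1ccc(-c2ccc(O)cc2)c(C(=C2C=CC(=O)C=C2)c2ccccc2)c1Br | intermediate
10 | 4-ethynylphenol | C#Cc1ccc(O)cc1 | starting material
11 | selaginellin A | Cc1ccc(-c2ccc(O)cc2)c(C(=C2C=CC(=O)C=C2)c2ccccc2)c1C#Cc1ccc(O)cc1 | target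

## Count and risks

Total step count: 3. Longest linear sequence: 3 steps (1 → 7 → 9 → 11). All three steps carry risk; step 3 and step 1 are the most exposed, step 2 less so.

**Step 1 (addition of a hindered, thermally fragile aryllithium to the ketone and one-pot dearomatisation).** The fallback sets out from aryllithium 3 and comes back at 7. 3 is trapped at −78 °C with benzaldehyde, a fast and unhindered addition, to give lithium (2,6-dibromo-3-methylphenyl)(phenyl)methoxide F1. Quenching with dilute HCl gives the benzhydrol (2,6-dibromo-3-methylphenyl)(phenyl)methanol F2. F2 alkylates phenol (5 eq) para-selectively in a dehydrative Friedel–Crafts reaction (TfOH 10 mol %, HFIP, rt) to the leuco phenol 4-[(2,6-dibromo-3-methylphenyl)(phenyl)methyl]phenol F3. DDQ (1.1 eq, dioxane, rt) then dehydrogenates F3 to 7. The third ring thus enters as a phenol nucleophile, and the dienone ring is made by oxidation instead of dehydration.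

**Step 2 (site selectivity between the two C–Br bonds rests on sterics alone).** The fallback sets out from silyl ether 4 and comes back at 9. Purchased 2-bromo-4-iodotoluene (Cc1ccc(I)cc1Br) is lithiated between its halogens (LDA, THF, −78 °C) to 2-bromo-6-iodo-3-methylphenyllithium F4. F4 adds to 4 to give lithium (2-bromo-6-iodo-3-methylphenyl)(phenyl)[4-(trimethylsilyloxy)phenyl]methoxide F5. The acid treatment of step 1 gives 4-[(2-bromo-6-iodo-3-methylphenyl)(hydroxy)(phenyl)methyl]phenol F6 and then, by loss of water, 4-[(2-bromo-6-iodo-3-methylphenyl)(phenyl)methylidene]cyclohexa-2,5-dien-1-one F7. Suzuki coupling of F7 with 8 (Pd(PPh3)4, aq Na2CO3, DME, 40 °C) occurs at C–I only and gives 9. Halogen identity, not sterics, then decides the site.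

**Step 3 (oxidative addition at a di-ortho bromide next to the quinone methide, with a polymerisable free-phenol alkyne).** The fallback sets out from 9 and comes back at 11. 9 is coupled with trimethylsilylacetylene (5 eq, same catalyst, sealed tube, 80 °C), a small and robust alkyne that allows forcing conditions, to give 4-[{4'-hydroxy-4-methyl-3-[(trimethylsilyl)ethynyl]-[1,1'-biphenyl]-2-yl}(phenyl)methylidene]cyclohexa-2,5-dien-1-one F8. TBAF/AcOH (THF, 0 °C) removes silicon to give 4-[(3-ethynyl-4'-hydroxy-4-methyl-[1,1'-biphenyl]-2-yl)(phenyl)methylidene]cyclohexa-2,5-dien-1-one F9. A second Sonogashira coupling of F9 with the unhindered 4-iodophenol (Pd(PPh3)2Cl2, CuI, Et3N, THF, rt) gives 11.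

## Further compounds

F1 | step 1 | lithium (2,6-dibromo-3-methylphenyl)(phenyl)methoxide (racemic) | [Li]OC(c1ccccc1)c1c(Br)ccc(C)c1Br
F2 | step 1 | (2,6-dibromo-3-methylphenyl)(phenyl)methanol (racemic) | OC(c1ccccc1)c1c(Br)ccc(C)c1Br
F3 | step 1 | 4-[(2,6-dibromo-3-methylphenyl)(phenyl)methyl]phenol (racemic) | Oc1ccc(cc1)C(c1ccccc1)c1c(Br)ccc(C)c1Br
F4 | step 2 | 2-bromo-6-iodo-3-methylphenyllithium | [Li]c1c(I)ccc(C)c1Br
F5 | step 2 | lithium (2-bromo-6-iodo-3-methylphenyl)(phenyl)[4-(trimethylsilyloxy)phenyl]methoxide (racemic) | [Li]OC(c1ccccc1)(c1ccc(O[Si](C)(C)C)cc1)c1c(I)ccc(C)c1Br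
F6 | step 2 | 4-[(2-bromo-6-iodo-3-methylphenyl)(hydroxy)(phenyl)methyl]phenol (racemic) | OC(c1ccccc1)(c1ccc(O)cc1)c1c(I)ccc(C)c1Br
F7 | step 2 | 4-[(2-bromo-6-iodo-3-methylphenyl)(phenyl)methylidene]cyclohexa-2,5-dien-1-one | Cc1ccc(I)c(C(=C2C=CC(=O)C=C2)c2ccccc2)c1Br
F8 | step 3 | 4-[{4'-hydroxy-4-methyl-3-[(trimethylsilyl)ethynyl]-[1,1'-biphenyl]-2-yl}(phenyl)methylidene]cyclohexa-2,5-dien-1-one | Cc1ccc(-c2ccc(O)cc2)c(C(=C2C=CC(=O)C=C2)c2ccccc2)c1C#C[Si](C)(C)C
F9 | step 3 | 4-[(3-ethynyl-4'-hydroxy-4-methyl-[1,1'-biphenyl]-2-yl)(phenyl)methylidene]cyclohexa-2,5-dien-1-one | Cc1ccc(-c2ccc(O)cc2)c(C(=C2C=CC(=O)C=C2)c2ccccc2)c1C#C
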